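## The problem

The target is a spiro[5.5]undecane of the chamigrene type. The atoms are numbered C1 (=CH2), C2, C3, C4 (CHOH), C5 (CHBr), C6 (CMe2), C7 (spiro), C8, C9, C10 (carbinol bearing CH2Cl), C11 (C=O) and C12, with ring A = C2–C7 and ring B = C7–C12. The hardest bond is C6–C7, because it joins two fully substituted carbons, one of them the stereogenic spiro atom. There are four stereocentres: C4–OH and C5–Br are cis to each other and to C12, and the C10 hydroxyl is cis to C6 across ring B. C4 can be set from C5 by hydride reduction of an α-bromo ketone. C5 has to be set from C7 through the conformation of ring A, because C6 carries two identical methyl groups. C10 is four atoms from C7 and feels it only through the chair of ring B. C7 is therefore the centre from which the others derive and must be set absolutely. The α-ketol with its β-chloride closes to an epoxide or fragments with base, and the exocyclic C2 methylene moves into conjugation once C4 is a ketone. The three oxygenated carbons C2, C4 and C11 must be told apart, and so must C3 from C5 and C10 from C12 in the enolisations. What makes a short construction possible is that C7 is β to the ring B carbonyl C11 and that C6 is the Markovnikov radical of an isopropenyl group. A tertiary radical at C6 adding to a C7=C12 enone closes ring A and creates the spiro centre in one step.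

## Retrosynthesis

The chlorohydrin of target 29 is cut first at C–Cl, giving spiro-epoxy ketone 28, then at C10–O, giving α-methylene ketone 27, then at the exocyclic carbon, giving ketone 24. Ring B is left for last because neither the epoxide nor the chloro ketol would survive the strong bases and hydrides needed in ring A. The forward steps must enolise C11 towards C10 and deliver oxygen to the C10 face cis to C6.

Ketone 24 comes from its ethylene ketal 23, and the cis-bromohydrin of 23 from α-bromo ketone 22 by hydride addition (C4–H). Bromoketone 22 is traced through dienol ether 21 to γ-bromo vinylogous ester 20 (C2=C1 bond) and on to vinylogous ester 18 (C5–Br bond). Bromine has to go in while C3 is an sp2 carbon of the vinylogous ester. In a C4 ketone with the methylene already in place, C3 is doubly activated and would be brominated instead. The methylene is then revealed by carbonyl methylenation and kinetic hydrolysis, never by enolisation.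

Vinylogous ester 18 is the enol ether of ring A dione 17, which comes from diol 16, its bis-silyl ether 15 and ketone 14. These are changes of functional groups only. The C11 ketal is needed because 18–22 meet a lithium amide, a titanium methylidene and an aluminium hydride.

Spiro ketone 14 is cut at C6–C7 to enone 13, in which C6 is an isopropenyl carbon and C7 the β-carbon of a cyclohexenone. This removes the ring, the quaternary–quaternary bond and the spiro stereocentre in one cut. C2 is carried as a silyloxy carbinol and not as a ketone: an acyl group on C7 would make the alkene an ene-dione, and the less hindered C12 would then compete as a 7-endo acceptor. With C11 as the only carbonyl, C7 is the one electrophilic carbon. The cis silyloxy groups at C2 and C4 are there to fix the chair through which C7 is set; both are oxidised later.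

Enone 13 comes from ketal 12, and 12 from syn-diol 11, which is the 1,3-syn reduction product of β-hydroxy enone 10. Syn is required because only the syn isomer can place both oxygens equatorial in the cyclisation chair.

Ketone 10 is cut at C2–C7 into Weinreb amide 5 and vinyllithium 9, made from bromo ketal 8. The cut is convergent and puts the C2 carbonyl where the directed reduction needs it.

Amide 5 comes from hydroxy ester 4, which is the opening product of epoxy ester 2 with isopropenylmagnesium bromide 3. Epoxide 2 comes from the commercial chlorohydrin ester 1, the source of all chirality. Bromo ketal 8 comes from bromo enone 7 and cyclohexane-1,3-dione 6.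

## Roads not taken

Alternative 1: Here ring B is built onto a finished ring A by cutting C7–C8 and C11–C12. A chiral primary amine would add C7 of hydroxymethylene ketone A1 to methyl vinyl ketone A2, and the methyl ketone would then condense with the formyl carbon to give dienone A3. The merits are real. The sequence to the spirocycle is short, the enantiocontrol is catalytic, and A3 already carries the ring A vinylogous ester that the chosen plan reaches only after compound 17. On step count to the spirocycle this road is better. Its weak points are two. C7 in A1 sits between an acyl group and the CMe2 carbon, so the quaternary centre must form intermolecularly next to a quaternary carbon, where iminium–enamine catalysis is slow and its selectivity uncertain. A3 also carries the ring B carbonyl on C10 and the alkene at C11=C12, while the target needs the carbinol at C10 and the carbonyl at C11, so a 1,2-transposition has to follow. The chosen plan sets against the shorter opening an intramolecular radical bond formation that tolerates crowding and a product, 14, with oxygen already on C11.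

Alternative 2: This road cuts C8–C9 and C10–C11. Zerovalent nickel with a chiral ligand would couple the carbonyl of prochiral spiro cyclobutanone A4 with silyl alkyne A5, cleave one of the two enantiotopic acyl–CH2 bonds and give cyclohexenone A6. It is better than the chosen plan in how it maps ring B: C10 arrives with its carbon substituent and C11 as the ketone, so no late methylenation and no C10 against C12 question arise. Its weak points are as follows. The two CH2 groups of A4 differ only through the distant C2 carbonyl and C6 dimethyl groups, so enantiodiscrimination is asked of a catalyst with little precedent for it in the intermolecular reaction. A4 itself still needs a quaternary C7 beside CMe2. The silyl group must be removed and a hydroxyl placed on a tetrasubstituted enone carbon with control from C7. The chosen plan sets against the better ring B mapping a spiro centre derived from a cheap chiral-pool carbinol by a precedented diastereoselective step.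

Alternative 3: The cut is C9–C10. A Lewis acid would chelate the hydroxy ketone of spiro acylcyclopentanol A7 and ring carbon C9 would migrate from the carbinol carbon to the acyl carbon, giving ketol A8. This creates the whole ring B array (tertiary carbinol, chloromethyl group and ketone) in one stereospecific step. For C10 it is more direct than the three-step end of the chosen plan, and its stereochemical transfer from a neighbouring centre is likely more reliable than the remote control used there. Its weak points: C7 must be set by some other means beforehand, and the carbinol centre of A7 must be made with the correct sense relative to C7. Migration of C12 in place of C9 would give the isomeric ketol. A8 would then have to pass through the ring A sequence (lithium amide, titanium methylidene, aluminium hydride) with a free chloro ketol, which it would not survive. The chosen plan sets against the more direct C10 construction the freedom to finish ring A first and touch ring B last.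

Key step: step 10

Remark on the chemistry: all names use the atom numbers C1–C12 defined above; dione 17 is written as the diketone although it should be largely enolised.

## Route

Step 1
Reactants: 1 ethyl (3S)-4-chloro-3-hydroxybutanoate
Product: 2 ethyl 2-[(2S)-oxiran-2-yl]acetate
Conditions: Ag2O, 1,2-dimethoxyethane, 60 °C, dark
Reagents that add atoms: none
Why: Intramolecular Williamson closure of the chlorohydrin; Ag2O takes up chloride without the strong base that would isomerise the β,γ-epoxy ester to the 4-hydroxycrotonate, and the carbinol stereocentre is not touched.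

Step 2
Reactants: 2 ethyl 2-[(2S)-oxiran-2-yl]acetate; 3 isopropenylmagnesium bromide
Product: 4 ethyl (3R)-3-hydroxy-5-methylhex-5-enoate
Conditions: CuI (10 mol%), THF, −40 °C; aq. NH4Cl
Reagents that add atoms: none
Why: Copper-catalysed Grignard opening of a terminal epoxide at its CH2 carbon, faster than addition to the ester at this temperature; the stereocentre is retained and only its descriptor changes.

Step 3
Reactants: 4 ethyl (3R)-3-hydroxy-5-methylhex-5-enoate
Product: 5 (3R)-3-hydroxy-N-methoxy-N,5-dimethylhex-5-enamide
Conditions: MeNH(OMe)·HCl, i-PrMgCl (3.2 equiv), THF, −20 → 0 °C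
Reagents that add atoms: N,O-dimethylhydroxylamine hydrochloride, CNOC.Cl
Why: Weinreb amide formation by aminolysis of the ester with the magnesium amide, which tolerates the free β-hydroxyl as its magnesium alkoxide.

Step 4
Reactants: 6 cyclohexane-1,3-dione
Product: 7 3-bromocyclohex-2-en-1-one
Conditions: (COBr)2, DMF (cat.), CH2Cl2, 0 °C → rt
Reagents that add atoms: oxalyl bromide, O=C(Br)C(=O)Br
Why: Vilsmeier-type activation of the enol oxygen and addition–elimination of bromide, the usual conversion of a 1,3-dione into a β-halo enone.

Step 5
Reactants: 7 3-bromocyclohex-2-en-1-one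
Product: 8 7-bromo-1,4-dioxaspiro[4.5]dec-6-ene
Conditions: Me3SiOCH2CH2OSiMe3, Me3SiOTf (cat.), CH2Cl2, −78 → −20 °C
Reagents that add atoms: 1,2-bis(trimethylsilyloxy)ethane, C[Si](C)(C)OCCO[Si](C)(C)C
Why: Silyl-triflate-catalysed aprotic ketalisation at low temperature, which keeps the double bond in place and avoids the addition–elimination at the bromine-bearing carbon that a free diol with protic acid would allow.

Step 6
Reactants: 8 7-bromo-1,4-dioxaspiro[4.5]dec-6-ene; 5 (3R)-3-hydroxy-N-methoxy-N,5-dimethylhex-5-enamide
Product: 10 (3R)-3-hydroxy-5-methyl-1-(1,4-dioxaspiro[4.5]dec-6-en-7-yl)hex-5-en-1-one, via ketal vinyllithium 9 (not isolated)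
Conditions: 8, t-BuLi (2.0 equiv), THF, −78 °C; then 5 (deprotonated with i-PrMgCl, 1.0 equiv), −78 → −40 °C; aq. NH4Cl
Reagents that add atoms: none
Why: Bromine–lithium exchange gives a β-acyl vinyl anion equivalent whose addition to the Weinreb amide stops at the chelated tetrahedral intermediate, so the ketone appears only on work-up; this forms C2–C7 and leaves C4 untouched.

Step 7
Reactants: 10 (3R)-3-hydroxy-5-methyl-1-(1,4-dioxaspiro[4.5]dec-6-en-7-yl)hex-5-en-1-one
Product: 11 (1R,3R)-5-methyl-1-(1,4-dioxaspiro[4.5]dec-6-en-7-yl)hex-5-ene-1,3-diol
Conditions: Et2BOMe, NaBH4, THF/MeOH 4:1, −78 °C; MeOH co-evaporation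
Reagents that add atoms: none
Why: Narasaka–Prasad reduction: the six-membered boron chelate of the β-hydroxy ketone is attacked by external hydride on the face that leads to the chair-like product, so C4 sets C2 in the 1,3-syn sense; chelation also activates the carbonyl for 1,2-reduction of the enone.

Step 8
Reactants: 11 (1R,3R)-5-methyl-1-(1,4-dioxaspiro[4.5]dec-6-en-7-yl)hex-5-ene-1,3-diol
Product: 12 7-[(1R,3R)-1,3-bis(tert-butyldimethylsilyloxy)-5-methylhex-5-en-1-yl]-1,4-dioxaspiro[4.5]dec-6-ene
Conditions: t-BuMe2SiCl, imidazole, DMAP (cat.), DMF, 40 °C
Reagents that add atoms: tert-butyldimethylsilyl chloride, CC(C)(C)[Si](C)(C)Cl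
Why: Standard silylation of two secondary alcohols under basic conditions that leave the allylic ketal alone; the ethers prevent oxa-Michael addition of the C4 hydroxyl to C7 once the enone is freed.

Step 9
Reactants: 12 7-[(1R,3R)-1,3-bis(tert-butyldimethylsilyloxy)-5-methylhex-5-en-1-yl]-1,4-dioxaspiro[4.5]dec-6-ene
Product: 13 3-[(1R,3R)-1,3-bis(tert-butyldimethylsilyloxy)-5-methylhex-5-en-1-yl]cyclohex-2-en-1-one
Conditions: PPTS (cat.), acetone/H2O 10:1, rt
Reagents that add atoms: water, O
Why: Hydrolysis of an allylic ketal, which is much faster than that of a saturated ketal, so that a weak acid is enough and the silyl ethers stay on.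

Step 10
Reactants: 13 3-[(1R,3R)-1,3-bis(tert-butyldimethylsilyloxy)-5-methylhex-5-en-1-yl]cyclohex-2-en-1-one
Product: 14 (1R,3R,6S)-1,3-bis(tert-butyldimethylsilyloxy)-5,5-dimethylspiro[5.5]undecan-8-one
Conditions: Fe(acac)3 (0.3 equiv), PhSiH3 (2.5 equiv, slow addition), EtOH/ethylene glycol 5:1, 0.01 M, 60 °C, argon
Reagents that add atoms: none
Why: Fe(acac)3 and PhSiH3 in ethanol form an iron hydride that transfers a hydrogen atom to the CH2 terminus of the 1,1-disubstituted alkene, giving the tertiary C6 radical and divalent iron. The nucleophilic radical adds to C7, the β-carbon of the cyclohexenone, and the α-keto radical at C12 is reduced by divalent iron to the enolate and protonated by ethanol, which returns trivalent iron. The closest known reaction type is the iron-hydride reductive olefin–enone coupling (hydrogen-atom-transfer Giese addition), whose intramolecular form is known to join two fully substituted carbons. Ring A closes in the 6-exo-trig mode. The new stereocentre C7 is controlled by the cis silyloxy groups on C2 and C4: both must be equatorial in the chair transition state, because an axial oxygen on either carbon would meet the axial methyl group of C6. The enone turns so that C12–H, not C8H2, lies beside C3 (least allylic strain), which makes C12 axial on ring A and cis to both oxygens. The step needs 6-exo attack at C7 to win over 7-endo attack at C12; this is secured because C2 is a carbinol carbon, so C11 is the only carbonyl polarising the alkene and attack at C12 would give an unstabilised radical. It also needs cyclisation to outrun reduction of the radical, which the geminal methyl groups, high dilution and slow silane addition favour.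

Step 11
Reactants: 14 (1R,3R,6S)-1,3-bis(tert-butyldimethylsilyloxy)-5,5-dimethylspiro[5.5]undecan-8-one
Product: 15 C11 ethylene ketal of 14
Conditions: Me3SiOCH2CH2OSiMe3, Me3SiOTf (cat.), CH2Cl2, −78 → −20 °C
Reagents that add atoms: 1,2-bis(trimethylsilyloxy)ethane, C[Si](C)(C)OCCO[Si](C)(C)C
Why: Silyl-triflate-catalysed ketalisation of the only ketone; the conditions are aprotic and cold, so the secondary silyl ethers are kept.

Step 12
Reactants: 15 C11 ethylene ketal of 14
Product: 16 (2R,4R,7S)-ring A 2,4-diol C11 ethylene ketal
Conditions: Bu4NF, THF, 50 °C
Reagents that add atoms: none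
Why: Fluoride cleavage of both silyl ethers; warming is needed for the neopentyl C2 ether and the ketal is inert to fluoride.

Step 13
Reactants: 16 (2R,4R,7S)-ring A 2,4-diol C11 ethylene ketal
Product: 17 (7S)-ring A 2,4-dione C11 ethylene ketal
Conditions: Dess–Martin periodinane (3 equiv), NaHCO3, CH2Cl2, 0 °C → rt
Reagents that add atoms: none
Why: Dess–Martin oxidation takes 1,3-diols through the β-hydroxy ketone to the 1,3-dione without retro-aldol cleavage, and the buffer protects the ketal; the stereocentres C2 and C4 are removed as planned and C7 remains.

Step 14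
Reactants: 17 (7S)-ring A 2,4-dione C11 ethylene ketal
Product: 18 (7S)-4-isobutoxy-2-oxo-3-ene (ring A vinylogous ester) C11 ethylene ketal
Conditions: i-BuOH (5 equiv), TsOH·H2O (cat.), benzene, reflux, Dean–Stark
Reagents that add atoms: 2-methylpropan-1-ol, CC(C)CO
Why: Acid-catalysed enol etherification of a 1,3-dione under water removal; the alcohol ends on C4, the carbonyl remote from the quaternary C7, as is usual for 4,4-disubstituted cyclohexane-1,3-diones, and the dioxolane survives because no water is present.

Step 15
Reactants: 18 (7S)-4-isobutoxy-2-oxo-3-ene (ring A vinylogous ester) C11 ethylene ketal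
Product: 20 (5R,7S)-5-bromo vinylogous ester C11 ethylene ketal, via silyl dienol ether 19 (not isolated)
Conditions: LiN(iPr)2, THF, −78 °C; Me3SiCl; then NBS, NaHCO3, THF, −78 °C
Reagents that add atoms: N-bromosuccinimide, O=C1CCC(=O)N1Br
Why: The α′ carbon C7 is quaternary, so the amide removes a γ-proton at C5; O-silylation gives the 2-alkoxy-4-silyloxy diene 19, which reacts with electrophilic bromine at its terminal carbon C5 as 1,3-dioxygenated dienes do (vinylogous α-bromination). C5 is set relative to C7: the C12 arm carrying the dioxolane should prefer the equatorial position on ring A with bromine cis to it, and bromide exchange with LiBr on this allylic bromide is available to equilibrate C5.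

Step 16
Reactants: 20 (5R,7S)-5-bromo vinylogous ester C11 ethylene ketal
Product: 22 (5R,7R)-5-bromo-2-methylene-4-ketone C11 ethylene ketal, via bromo dienol ether 21 (not isolated)
Conditions: Cp2Ti(μ-Cl)(μ-CH2)AlMe2, pyridine (cat.), THF/toluene, −40 → 0 °C; basic alumina filtration; then oxalic acid, THF/H2O, 0 °C
Reagents that add atoms: Tebbe reagent Cp2Ti(μ-Cl)(μ-CH2)AlMe2, C[Al-]1(C)C[Ti]([Cl+]1)(C2C=CC=C2)C2C=CC=C2; water, O
Why: Tebbe olefination methylenates the hindered, ester-like C2 carbonyl under non-basic conditions. The 1-alkoxy diene 21 is protonated kinetically at C3, the α-carbon of the dienol ether, so mild aqueous acid releases the C4 ketone with the double bond left exocyclic.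

Step 17
Reactants: 22 (5R,7R)-5-bromo-2-methylene-4-ketone C11 ethylene ketal
Product: 23 (4S,5R,7R)-cis-bromohydrin C11 ethylene ketal
Conditions: i-Bu2AlH, CH2Cl2, −78 °C; aq. potassium sodium tartrate
Reagents that add atoms: none
Why: Reduction of an α-bromo ketone to the cis-bromohydrin: the hydride comes from the equatorial side, away from the axial methyl group on C6 and anti to the C–Br bond, so C5 sets C4 with the hydroxyl axial and cis to bromine. The cold, non-basic hydride does not move the C2 methylene into conjugation.

Step 18
Reactants: 23 (4S,5R,7R)-cis-bromohydrin C11 ethylene ketal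
Product: 24 (4S,5R,7R)-5-bromo-4-hydroxy-2-methylene C11 ketone
Conditions: PPTS, acetone/H2O 10:1, 50 °C
Reagents that add atoms: water, O
Why: Mild acidic hydrolysis of the dioxolane; the weak acid does not protonate the 1,1-disubstituted alkene and the neopentyl bromide does not ionise.

Step 19
Reactants: 24 (4S,5R,7R)-5-bromo-4-hydroxy-2-methylene C11 ketone
Product: 27 (4S,5R,7R)-10-methylene C11 ketone, via Mannich base 25 (not isolated), via ammonium iodide 26 (not isolated)
Conditions: LiN(SiMe3)2 (2.2 equiv), THF, −78 °C; [Me2N=CH2]I, −78 → 0 °C; aqueous work-up; then MeI, CH2Cl2, rt; then aq. NaHCO3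
Reagents that add atoms: dimethylmethyleneiminium iodide, C=[N+](C)C.[I-]
Why: Kinetic deprotonation of the C11 ketone occurs at C10 because C12 is neopentyl (the second equivalent of base holds the C4 hydroxyl as its alkoxide); Mannich reaction with the iminium salt, exhaustive methylation and mild base give the exocyclic enone (Eschenmoser methylenation).

Step 20
Reactants: 27 (4S,5R,7R)-10-methylene C11 ketone
Product: 28 (4S,5R,7R,10R)-C10 spiro-epoxy C11 ketone
Conditions: 30% aq. H2O2, NaOH (0.2 equiv), MeOH, 0 °C
Reagents that add atoms: hydrogen peroxide, OO
Why: Weitz–Scheffer epoxidation: hydroperoxide adds to the exocyclic CH2 and the enolate closes onto oxygen. Ring B is held in the chair with C6 equatorial and C2 axial on C7, and the C10–O bond forms axially on the face away from C2, so the oxygen should come out cis to C6. The nucleophilic oxidant leaves the electron-rich C2 methylene alone.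

Step 21
Reactants: 28 (4S,5R,7R,10R)-C10 spiro-epoxy C11 ketone
Product: 29 CNP0273087.1
Conditions: LiCl, AcOH, THF, rt
Reagents that add atoms: lithium chloride, [Li+].[Cl-]
Why: Acid-assisted SN2 opening of the epoxide by chloride at its unsubstituted CH2 carbon, which leaves the C10–O bond and the C10 configuration intact and gives the tertiary chloro ketol; the weak acid does not isomerise the exocyclic alkene.

## Compound list

1 | ethyl (3S)-4-chloro-3-hydroxybutanoate | CCOC(=O)C[C@H](O)CCl | starting material
2 | ethyl 2-[(2S)-oxiran-2-yl]acetate | CCOC(=O)C[C@H]1CO1 | intermediate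
3 | isopropenylmagnesium bromide | CC(=C)[Mg]Br | starting material
4 | ethyl (3R)-3-hydroxy-5-methylhex-5-enoate | CCOC(=O)C[C@H](O)CC(C)=C | intermediate
5 | (3R)-3-hydroxy-N-methoxy-N,5-dimethylhex-5-enamide | CON(C)C(=O)C[C@H](O)CC(C)=C | intermediate
6 | cyclohexane-1,3-dione | O=C1CCCC(=O)C1 | starting material
7 | 3-bromocyclohex-2-en-1-one | O=C1C=C(Br)CCC1 | intermediate
8 | 7-bromo-1,4-dioxaspiro[4.5]dec-6-ene | BrC1=CC2(CCC1)OCCO2 | intermediate
9 | 1,4-dioxaspiro[4.5]dec-6-en-7-yllithium (not isolated) | [Li]C1=CC2(CCC1)OCCO2 | intermediate
10 | (3R)-3-hydroxy-5-methyl-1-(1,4-dioxaspiro[4.5]dec-6-en-7-yl)hex-5-en-1-one | C=C(C)C[C@@H](O)CC(=O)C1=CC2(CCC1)OCCO2 | intermediate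
11 | (1R,3R)-5-methyl-1-(1,4-dioxaspiro[4.5]dec-6-en-7-yl)hex-5-ene-1,3-diol (syn) | C=C(C)C[C@@H](O)C[C@@H](O)C1=CC2(CCC1)OCCO2 | intermediate
12 | 7-[(1R,3R)-1,3-bis(tert-butyldimethylsilyloxy)-5-methylhex-5-en-1-yl]-1,4-dioxaspiro[4.5]dec-6-ene | C=C(C)C[C@@H](O[Si](C)(C)C(C)(C)C)C[C@@H](O[Si](C)(C)C(C)(C)C)C1=CC2(CCC1)OCCO2 | intermediate
13 | 3-[(1R,3R)-1,3-bis(tert-butyldimethylsilyloxy)-5-methylhex-5-en-1-yl]cyclohex-2-en-1-one | C=C(C)C[C@@H](O[Si](C)(C)C(C)(C)C)C[C@@H](O[Si](C)(C)C(C)(C)C)C1=CC(=O)CCC1 | intermediate
14 | (1R,3R,6S)-1,3-bis(tert-butyldimethylsilyloxy)-5,5-dimethylspiro[5.5]undecan-8-one (C2 and C4 silyloxy groups cis to each other and to C12; C11 ketone) | CC(C)(C)[Si](C)(C)O[C@@H]1C[C@H](O[Si](C)(C)C(C)(C)C)CC(C)(C)[C@@]12CCCC(=O)C2 | intermediate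
15 | C11 ethylene ketal of 14 | CC(C)(C)[Si](C)(C)O[C@@H]1C[C@H](O[Si](C)(C)C(C)(C)C)CC(C)(C)[C@@]12CCCC3(OCCO3)C2 | intermediate
16 | (2R,4R,7S)-ring A 2,4-diol, C11 ethylene ketal | O[C@@H]1C[C@H](O)CC(C)(C)[C@@]12CCCC3(OCCO3)C2 | intermediate
17 | (7S)-ring A 2,4-dione, C11 ethylene ketal | O=C1CC(=O)CC(C)(C)[C@@]12CCCC3(OCCO3)C2 | intermediate
18 | (7S)-vinylogous ester: C2 ketone, C3=C4 with isobutoxy on C4, C11 ethylene ketal | O=C1C=C(OCC(C)C)CC(C)(C)[C@@]12CCCC3(OCCO3)C2 | intermediate
19 | (7S)-2-trimethylsilyloxy-4-isobutoxy-2,4-diene, C11 ethylene ketal (not isolated) | C[Si](C)(C)OC1=CC(OCC(C)C)=CC(C)(C)[C@@]12CCCC3(OCCO3)C2 | intermediate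
20 | (5R,7S)-5-bromo vinylogous ester, bromine cis to C12, C11 ethylene ketal | O=C1C=C(OCC(C)C)[C@H](Br)C(C)(C)[C@@]12CCCC3(OCCO3)C2 | intermediate
21 | (5R,7R)-5-bromo-4-isobutoxy-2-methylene-3-ene, C11 ethylene ketal (not isolated) | C=C1C=C(OCC(C)C)[C@H](Br)C(C)(C)[C@@]12CCCC3(OCCO3)C2 | intermediate
22 | (5R,7R)-5-bromo-2-methylene-4-ketone, C11 ethylene ketal | C=C1CC(=O)[C@H](Br)C(C)(C)[C@@]12CCCC3(OCCO3)C2 | intermediate
23 | (4S,5R,7R)-5-bromo-4-hydroxy-2-methylene, hydroxyl and bromine cis, C11 ethylene ketal | C=C1C[C@H](O)[C@H](Br)C(C)(C)[C@@]12CCCC3(OCCO3)C2 | intermediate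
24 | (4S,5R,7R)-5-bromo-4-hydroxy-2-methylene C11 ketone | C=C1C[C@H](O)[C@H](Br)C(C)(C)[C@@]12CCCC(=O)C2 | intermediate
25 | 10-(dimethylaminomethyl) derivative of 24, C10 either epimer (not isolated) | C=C1C[C@H](O)[C@H](Br)C(C)(C)[C@@]12CCC(CN(C)C)C(=O)C2 | intermediate
26 | 10-(trimethylammoniomethyl) iodide of 24, C10 either epimer (not isolated) | C=C1C[C@H](O)[C@H](Br)C(C)(C)[C@@]12CCC(C[N+](C)(C)C)C(=O)C2.[I-] | intermediate
27 | (4S,5R,7R)-5-bromo-4-hydroxy-2,10-dimethylene C11 ketone | C=C1C[C@H](O)[C@H](Br)C(C)(C)[C@@]12CCC(=C)C(=O)C2 | intermediate
28 | (4S,5R,7R,10R)-C10 spiro-oxirane C11 ketone, epoxide oxygen cis to C6 | C=C1C[C@H](O)[C@H](Br)C(C)(C)[C@@]12CC[C@@]3(CO3)C(=O)C2 | intermediate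
29 | CNP0273087.1, (4S,5R,7R,10S) | C=C1C[C@H](O)[C@H](Br)C(C)(C)[C@@]12CC[C@@](O)(CCl)C(=O)C2 | target

## Step count and risks

Total: 21 steps. Longest linear sequence: 19 steps (steps 1–3 and 6–21); steps 4 and 5 form the two-step side branch.

Step 10 (key step). The most likely failures are two. The C6 radical may be reduced by a second hydrogen-atom transfer before it reaches the crowded C7. It may also take the allylic, oxygen-bearing hydrogen of C2 in a 1,5-shift; a deuterium at C2, from NaBD4 in step 7, would slow this shift and is lost later on oxidation. The fallback changes the acceptor and sets out from 10. Silylation of the C4 hydroxyl gives the β-silyloxy enone ketal F1, and PPTS in wet acetone frees the 3-acylcyclohexenone F2, in which C2 is a ketone and no 1,5-shift is possible. Fe(acac)3 and PhSiH3 then give the spiro diketone F3 through the chair with the C4 silyloxy group equatorial and the acyl enone s-trans, which leads to the same C7 configuration. The unhindered C11 ketone is ketalised selectively to F4, fluoride buffered with acetic acid gives the β-hydroxy ketone F5, and Dess–Martin oxidation returns to the route at 17. This variant is one step shorter but exposes the 7-endo attack at C12 that the main route excludes, which is why it is the reserve.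

Step 15. Bromine may enter at C3 instead of C5 or twice. Facial selectivity at C5 may also be poor, because the two arms of ring B at C7 differ only beyond the first carbon; the bromide-exchange equilibration named in the step is the first remedy. The fallback places the halogen by kinetic α′-enolate chemistry and sets out from 18. Addition of LiCH2OCH2OMe (from Bu3SnCH2OCH2OMe and n-BuLi, with CeCl3) to the C2 carbonyl and dilute oxalic acid give, by Stork–Danheiser transposition, the 2-(methoxymethoxymethyl) enone F6 with the ketone on C4. LiN(iPr)2 and Me3SiCl then NBS brominate the α′ carbon C5 to give F7. i-Bu2AlH gives the cis-bromohydrin allylic alcohol F8, and HCl in methanol removes the acetal and the ketal to give the diol ketone F9. ClCO2Me and pyridine acylate the primary allylic hydroxyl to give the carbonate F10. Pd(OAc)2, PBu3, HCO2H and Et3N then deliver hydride to the ring terminus of the allyl unit, which moves the double bond to the exocyclic position and rejoins the route at 24.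

Step 16. The aluminium centre of the reagent may ionise the allylic bromide, and the double bond may slip into conjugation with the new ketone during hydrolysis. The fallback is a Peterson olefination and sets out from 20. Me3SiCH2MgCl with CeCl3 adds to the C2 carbonyl to give the β-hydroxysilane F11. Dilute acid then hydrolyses the enol ether and eliminates silanol across C2–C1 only, which fixes the position of the alkene and returns to the route at 22.

Step 20. Facial selectivity at C10 may be poor, because C7 acts on C10 only through the chair of ring B. The fallback replaces substrate control by catalyst control and a different activation: iminium catalysis with a chiral primary amine salt (9-amino-9-deoxy-epi-quinine trifluoroacetate or its pseudo-enantiomer) and aqueous H2O2. It sets out from 27 and comes back at 28 without new intermediates.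

Further compounds
F1 | step 10 | (3R)-3-(tert-butyldimethylsilyloxy)-5-methyl-1-(1,4-dioxaspiro[4.5]dec-6-en-7-yl)hex-5-en-1-one | C=C(C)C[C@@H](O[Si](C)(C)C(C)(C)C)CC(=O)C1=CC2(CCC1)OCCO2
F2 | step 10 | 3-[(3R)-3-(tert-butyldimethylsilyloxy)-5-methylhex-5-enoyl]cyclohex-2-en-1-one | C=C(C)C[C@@H](O[Si](C)(C)C(C)(C)C)CC(=O)C1=CC(=O)CCC1
F3 | step 10 | (3R,6S)-3-(tert-butyldimethylsilyloxy)-5,5-dimethylspiro[5.5]undecane-1,8-dione | O=C1C[C@H](O[Si](C)(C)C(C)(C)C)CC(C)(C)[C@@]12CCCC(=O)C2
F4 | step 10 | C11 ethylene ketal of F3 | O=C1C[C@H](O[Si](C)(C)C(C)(C)C)CC(C)(C)[C@@]12CCCC3(OCCO3)C2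
F5 | step 10 | 4-hydroxy-2-ketone, C11 ethylene ketal | O=C1C[C@H](O)CC(C)(C)[C@@]12CCCC3(OCCO3)C2
F6 | step 15 | 2-(methoxymethoxymethyl)-2-en-4-one, C11 ethylene ketal | COCOCC1=CC(=O)CC(C)(C)[C@@]12CCCC3(OCCO3)C2
F7 | step 15 | 5-bromo derivative of F6, bromine cis to C12 | COCOCC1=CC(=O)[C@H](Br)C(C)(C)[C@@]12CCCC3(OCCO3)C2
F8 | step 15 | cis-bromohydrin from F7 (C4 alcohol, C2=C3 alkene) | COCOCC1=C[C@H](O)[C@H](Br)C(C)(C)[C@@]12CCCC3(OCCO3)C2
F9 | step 15 | 2-(hydroxymethyl)-2-ene cis-bromohydrin C11 ketone | OCC1=C[C@H](O)[C@H](Br)C(C)(C)[C@@]12CCCC(=O)C2
F10 | step 15 | primary allylic methyl carbonate of F9 | COC(=O)OCC1=C[C@H](O)[C@H](Br)C(C)(C)[C@@]12CCCC(=O)C2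
F11 | step 16 | 2-hydroxy-2-(trimethylsilylmethyl) adduct of 20, C2 either epimer | C[Si](C)(C)CC1(O)C=C(OCC(C)C)[C@H](Br)C(C)(C)[C@@]12CCCC3(OCCO3)C2
F0 | step 20 | none | none
A1 | alternative 1 | 3-isobutoxy-6,6-dimethyl-2-oxocyclohex-3-ene-1-carbaldehyde (hydroxymethylene ketone) | O=CC1C(=O)C=C(OCC(C)C)CC1(C)C
A2 | alternative 1 | methyl vinyl ketone | CC(=O)C=C
A3 | alternative 1 | spiro dienone with ring A vinylogous ester, ring B 4,4-disubstituted cyclohexenone | O=C1C=C(OCC(C)C)CC(C)(C)[C@@]12CCC(=O)C=C2
A4 | alternative 2 | prochiral spiro cyclobutanone with ring A vinylogous ester | O=C1CC2(C1)C(=O)C=C(OCC(C)C)CC2(C)C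
A5 | alternative 2 | tert-butyldimethyl[3-(trimethylsilyl)prop-2-ynyloxy]silane | C[Si](C)(C)C#CCO[Si](C)(C)C(C)(C)C
A6 | alternative 2 | spiro cyclohexenone with trimethylsilyl on C9 and silyloxymethyl on C10 | O=C1C=C(OCC(C)C)CC(C)(C)[C@@]12CC([Si](C)(C)C)=C(CO[Si](C)(C)C(C)(C)C)C(=O)C2
A7 | alternative 3 | spiro 1-(chloroacetyl)cyclopentan-1-ol with ring A vinylogous ester, carbinol epimer to be chosen for the chelated migration | O=C1C=C(OCC(C)C)CC(C)(C)[C@@]12CCC(O)(C(=O)CCl)C2
A8 | alternative 3 | spiro[5.5] chloromethyl ketol with ring A vinylogous ester | O=C1C=C(OCC(C)C)CC(C)(C)[C@@]12CC[C@@](O)(CCl)C(=O)C2
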